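Kazinol C is disconnected at the bond between the terminal CH2 of the propane tether and C-5 of the catechol ring (catechol numbering: OH at C-1/C-2, prenyl at C-3/C-4). One Negishi sp3–sp2 coupling joins a primary alkylzinc iodide, carrying the finished MOM-protected resorcinol ring with its 1,1-dimethylallyl group, to a 4,5-dibromo-3-prenylcatechol bis-MOM ether. The step exploits the three contiguous carbon substituents C-3/C-4/C-5 of the catechol ring: the outer C-5 bromide, flanked by H-6, reacts, while the inner C-4 bromide, buttressed by the C-3 prenyl group, is kept for the second prenylation. No hydrometalation is involved, so the three alkenes are untouched.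

Key step: step 7

Remark: the target has no stereocentre and no stereogenic double bond, so the SMILES defines one achiral compound and the route needs no stereocontrol.

Step 1
Reactants: 1 4,6-dibromobenzene-1,3-diol (4,6-dibromoresorcinol)
Product: 2 1,5-dibromo-2,4-bis(methoxymethoxy)benzene
Conditions: NaH (2.4 equiv), MOMCl (2.4 equiv), DMF, 0 °C to rt
Reagents that add atoms: chloromethyl methyl ether (MOMCl), COCCl
Why: Williamson-type O-alkylation of both phenoxides (MOM protection) should give ethers that survive the organolithium, palladium and zinc steps.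

Step 2
Reactants: 2 1,5-dibromo-2,4-bis(methoxymethoxy)benzene
Product: 4 3-[5-bromo-2,4-bis(methoxymethoxy)phenyl]propan-1-ol, via aryllithium 3 (not isolated)
Conditions: n-BuLi (1.05 equiv), THF, −78 °C; oxetane, BF3·OEt2 (promoter), −78 °C; aq. NaHCO3
Reagents that add atoms: oxetane, C1COC1
Why: Bromine–lithium exchange on the symmetric dibromide is faster than ring deprotonation and should stop at the monolithio stage with one equivalent, and BF3-activated ring opening of oxetane by the aryllithium delivers the three-carbon tether as a primary alcohol.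

Step 3
Reactants: 4 3-[5-bromo-2,4-bis(methoxymethoxy)phenyl]propan-1-ol
Product: 5 3-[2,4-bis(methoxymethoxy)-5-(2-methylbut-3-en-2-yl)phenyl]propan-1-ol
Conditions: prenylBpin (1.5 equiv), Pd(OAc)2 (3 mol %), t-BuXPhos (6 mol %), aq. K3PO4, MeCN, 70 °C
Reagents that add atoms: 3-methylbut-2-enylboronic acid pinacol ester (prenylBpin), CC(C)=CCB1OC(C)(C)C(C)(C)O1
Why: In this γ-selective Suzuki–Miyaura coupling of an allylboronate, SE2′ transmetalation places palladium on the tertiary carbon and the bulky di-tert-butylbiarylphosphine should force reductive elimination before σ–π–σ isomerisation, giving the 1,1-dimethylallyl arene.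

Step 4
Reactants: 5 3-[2,4-bis(methoxymethoxy)-5-(2-methylbut-3-en-2-yl)phenyl]propan-1-ol
Product: 6 1-(3-iodopropyl)-2,4-bis(methoxymethoxy)-5-(2-methylbut-3-en-2-yl)benzene
Conditions: I2, PPh3, imidazole, CH2Cl2, 0 °C to rt
Reagents that add atoms: iodine, II
Why: Appel iodination of the primary alcohol under imidazole buffering should leave the MOM ethers and the vinyl group intact.

Step 5
Reactants: 7 4,5-dibromobenzene-1,2-diol (4,5-dibromocatechol)
Product: 8 1,2-dibromo-4,5-bis(methoxymethoxy)benzene
Conditions: NaH (2.4 equiv), MOMCl (2.4 equiv), DMF, 0 °C to rt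
Reagents that add atoms: chloromethyl methyl ether (MOMCl), COCCl
Why: Williamson-type MOM protection of the catechol gives the directing groups needed for the next metalation.

Step 6
Reactants: 8 1,2-dibromo-4,5-bis(methoxymethoxy)benzene
Product: 11 1,2-dibromo-4,5-bis(methoxymethoxy)-3-(3-methylbut-2-en-1-yl)benzene (catechol numbering: prenyl at C-3, Br at C-4 and C-5), via aryllithium 9 (not isolated), via arylcopper 10 (not isolated)
Conditions: LDA (1.0 equiv), THF, −78 °C; CuBr·SMe2 (1.0 equiv), −78 °C; prenyl bromide, −78 to 0 °C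
Reagents that add atoms: prenyl bromide (1-bromo-3-methylbut-2-ene), CC(C)=CCBr
Why: LDA should remove one of the two equivalent ring protons, each acidified by a flanking OMOM group and bromine (directed ortho-metalation), at a temperature where loss of LiBr to an aryne is slow, and the arylcopper is then allylated in the SN2 sense to give the linear prenyl group.

Step 7
Reactants: 6 1-(3-iodopropyl)-2,4-bis(methoxymethoxy)-5-(2-methylbut-3-en-2-yl)benzene; 11 1,2-dibromo-4,5-bis(methoxymethoxy)-3-(3-methylbut-2-en-1-yl)benzene
Product: 13 2-bromo-1-{3-[2,4-bis(methoxymethoxy)-5-(2-methylbut-3-en-2-yl)phenyl]propyl}-4,5-bis(methoxymethoxy)-3-(3-methylbut-2-en-1-yl)benzene, via alkylzinc iodide 12 (not isolated)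
Conditions: Zn dust (activated), LiCl, THF, 40 °C; then 11 (1.2 equiv), PdCl2(dppf)·CH2Cl2 (5 mol %), THF, 50 °C
Reagents that add atoms: none
Why: Zinc inserts into the primary C–I bond of 6 (LiCl-assisted) to give alkylzinc iodide 12; Pd(0)(dppf) then adds oxidatively to one C–Br bond of 11, and transmetalation with 12 followed by reductive elimination forms the CH2–aryl bond, the wide bite angle of dppf letting reductive elimination outrun β-hydride elimination. The closest known reaction type is the Negishi alkyl–aryl coupling combined with site-selective mono-coupling of vicinal polybromoarenes at the less hindered halide. No ring is closed and no stereocentre is formed. The step needs site selectivity between the two bromides and must stop after one coupling: the outer C-5 bromide has H-6 as its second neighbour and lies para to the twisted, weakly donating OMOM group on C-2, whereas the inner C-4 bromide is flanked by the prenyl CH2 and lies para to the coplanar OMOM group on C-1, so it is both more hindered and more electron-rich. After the first coupling the remaining bromide carries two ortho carbon substituents and should react more slowly still, and 12 is the limiting reagent. Because the organometallic comes from an iodide and not from a hydrometalation, the vinyl group and the prenyl alkene do not interfere.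

Step 8
Reactants: 13 2-bromo-1-{3-[2,4-bis(methoxymethoxy)-5-(2-methylbut-3-en-2-yl)phenyl]propyl}-4,5-bis(methoxymethoxy)-3-(3-methylbut-2-en-1-yl)benzene
Product: 14 1-{3-[2,4-bis(methoxymethoxy)-5-(2-methylbut-3-en-2-yl)phenyl]propyl}-4,5-bis(methoxymethoxy)-2,3-bis(3-methylbut-2-en-1-yl)benzene (tetra-MOM kazinol C)
Conditions: prenylBpin (2 equiv), Pd-PEPPSI-IPent (4 mol %), 5 M aq. KOH, THF, 70 °C
Reagents that add atoms: 3-methylbut-2-enylboronic acid pinacol ester (prenylBpin), CC(C)=CCB1OC(C)(C)C(C)(C)O1
Why: This α-selective Suzuki–Miyaura prenylation uses a bulky NHC–palladium catalyst suited to di-ortho-substituted aryl bromides, and reductive elimination at the unhindered CH2 terminus of the allyl ligand should give the linear prenyl group.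

Step 9
Reactants: 14 tetra-MOM kazinol C
Product: 15 kazinol C, 5-{3-[2,4-dihydroxy-5-(2-methylbut-3-en-2-yl)phenyl]propyl}-3,4-bis(3-methylbut-2-en-1-yl)benzene-1,2-diol
Conditions: 2 M HCl, MeOH (degassed), rt to 40 °C
Reagents that add atoms: none
Why: Acid-catalysed acetal exchange with methanol (MOM cleavage) under dilute, mild conditions should free the four phenols faster than the ortho-prenyl groups can cyclise to chromans.

Compound list
1 | 4,6-dibromobenzene-1,3-diol | Oc1cc(O)c(Br)cc1Br | starting material
2 | 1,5-dibromo-2,4-bis(methoxymethoxy)benzene | COCOc1cc(OCOC)c(Br)cc1Br | intermediate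
3 | [5-bromo-2,4-bis(methoxymethoxy)phenyl]lithium | COCOc1cc(OCOC)c(Br)cc1[Li] | intermediate (not isolated)
4 | 3-[5-bromo-2,4-bis(methoxymethoxy)phenyl]propan-1-ol | COCOc1cc(OCOC)c(Br)cc1CCCO | intermediate
5 | 3-[2,4-bis(methoxymethoxy)-5-(2-methylbut-3-en-2-yl)phenyl]propan-1-ol | COCOc1cc(OCOC)c(C(C)(C)C=C)cc1CCCO | intermediate
6 | 1-(3-iodopropyl)-2,4-bis(methoxymethoxy)-5-(2-methylbut-3-en-2-yl)benzene | COCOc1cc(OCOC)c(C(C)(C)C=C)cc1CCCI | intermediate
7 | 4,5-dibromobenzene-1,2-diol | Oc1cc(Br)c(Br)cc1O | starting material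
8 | 1,2-dibromo-4,5-bis(methoxymethoxy)benzene | COCOc1cc(Br)c(Br)cc1OCOC | intermediate
9 | [2,3-dibromo-5,6-bis(methoxymethoxy)phenyl]lithium | COCOc1cc(Br)c(Br)c([Li])c1OCOC | intermediate (not isolated)
10 | [2,3-dibromo-5,6-bis(methoxymethoxy)phenyl]copper | COCOc1cc(Br)c(Br)c([Cu])c1OCOC | intermediate (not isolated)
11 | 1,2-dibromo-4,5-bis(methoxymethoxy)-3-(3-methylbut-2-en-1-yl)benzene | COCOc1cc(Br)c(Br)c(CC=C(C)C)c1OCOC | intermediate
12 | {3-[2,4-bis(methoxymethoxy)-5-(2-methylbut-3-en-2-yl)phenyl]propyl}zinc iodide | COCOc1cc(OCOC)c(C(C)(C)C=C)cc1CCC[Zn]I | intermediate (not isolated)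
13 | 2-bromo-1-{3-[2,4-bis(methoxymethoxy)-5-(2-methylbut-3-en-2-yl)phenyl]propyl}-4,5-bis(methoxymethoxy)-3-(3-methylbut-2-en-1-yl)benzene | COCOc1cc(OCOC)c(C(C)(C)C=C)cc1CCCc1cc(OCOC)c(OCOC)c(CC=C(C)C)c1Br | intermediate
14 | 1-{3-[2,4-bis(methoxymethoxy)-5-(2-methylbut-3-en-2-yl)phenyl]propyl}-4,5-bis(methoxymethoxy)-2,3-bis(3-methylbut-2-en-1-yl)benzene | COCOc1cc(OCOC)c(C(C)(C)C=C)cc1CCCc1cc(OCOC)c(OCOC)c(CC=C(C)C)c1CC=C(C)C | intermediate
15 | kazinol C | C=CC(C)(C)c1cc(CCCc2cc(O)c(O)c(CC=C(C)C)c2CC=C(C)C)c(O)cc1O | target

Total step count: 9. Longest linear sequence: 7 steps (steps 1, 2, 3, 4, 7, 8, 9).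

Steps most likely to fail

Step 7 (key coupling). The process at risk is discrimination between the two adjacent C–Br bonds of 11: oxidative addition at the inner bromide, or a second coupling after the first, would give isomeric or doubly alkylated material. The fallback removes the need for discrimination by symmetry and moves the C-3 prenylation behind the coupling. It sets out from 6 and 8. Zinc reagent 12, made from 6 as before, would be coupled under the same Pd/dppf conditions with an excess (3 equiv) of the symmetric dibromide 8 to give the monoalkylated bromide 1-bromo-2-{3-[2,4-bis(methoxymethoxy)-5-(2-methylbut-3-en-2-yl)phenyl]propyl}-4,5-bis(methoxymethoxy)benzene F1. LDA (THF, −78 °C) should then remove only the ring proton flanked by bromine and OMOM, to give the aryllithium F2; the proton next to the tether and the resorcinol-ring protons lack the acidifying bromine. Transmetalation with CuBr·SMe2 to the arylcopper F3 and allylation with prenyl bromide returns to the route at 13.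

Step 3 (reverse prenylation). The process at risk is loss of γ-selectivity, giving the linear prenyl isomer, or stalled oxidative addition at the electron-rich ortho-alkoxy bromide. The fallback builds the quaternary carbon by enolate arylation and sets out from 4. Silylation (TBSCl, imidazole, DMF) would give tert-butyl{3-[5-bromo-2,4-bis(methoxymethoxy)phenyl]propoxy}dimethylsilane F4. Pd-catalysed α-arylation of the lithium enolate of methyl isobutyrate (LiNCy2, Pd(dba)2, P(t-Bu)3, toluene, rt) would give methyl 2-[5-(3-{[tert-butyl(dimethyl)silyl]oxy}propyl)-2,4-bis(methoxymethoxy)phenyl]-2-methylpropanoate F5. DIBAL-H (CH2Cl2, −78 °C) would give 2-[5-(3-{[tert-butyl(dimethyl)silyl]oxy}propyl)-2,4-bis(methoxymethoxy)phenyl]-2-methylpropanal F6. Wittig methylenation (Ph3P=CH2, THF) would give tert-butyl{3-[2,4-bis(methoxymethoxy)-5-(2-methylbut-3-en-2-yl)phenyl]propoxy}dimethylsilane F7, and TBAF (THF) returns to the route at 5.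

Step 8 (second prenylation). The process at risk is slow oxidative addition at a bromide flanked by two ortho carbon substituents, with competing protodebromination or α/γ scrambling of the allyl group. The fallback avoids palladium and sets out from 13. Bromine–lithium exchange (n-BuLi, THF, −78 °C), which is much faster than any ring deprotonation, would give the aryllithium F8; CuBr·SMe2 would convert it into the arylcopper F9, and SN2 allylation with prenyl bromide returns to the route at 14.

Further compounds
F1 | step 7 | 1-bromo-2-{3-[2,4-bis(methoxymethoxy)-5-(2-methylbut-3-en-2-yl)phenyl]propyl}-4,5-bis(methoxymethoxy)benzene | C=CC(C)(C)c1cc(CCCc2cc(OCOC)c(OCOC)cc2Br)c(OCOC)cc1OCOC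
F2 | step 7 | aryllithium from F1 (Li between Br and OMOM) | C=CC(C)(C)c1cc(CCCc2cc(OCOC)c(OCOC)c([Li])c2Br)c(OCOC)cc1OCOC
F3 | step 7 | arylcopper from F2 | C=CC(C)(C)c1cc(CCCc2cc(OCOC)c(OCOC)c([Cu])c2Br)c(OCOC)cc1OCOC
F4 | step 3 | tert-butyl{3-[5-bromo-2,4-bis(methoxymethoxy)phenyl]propoxy}dimethylsilane | COCOc1cc(OCOC)c(Br)cc1CCCO[Si](C)(C)C(C)(C)C
F5 | step 3 | methyl 2-[5-(3-{[tert-butyl(dimethyl)silyl]oxy}propyl)-2,4-bis(methoxymethoxy)phenyl]-2-methylpropanoate | COCOc1cc(OCOC)c(C(C)(C)C(=O)OC)cc1CCCO[Si](C)(C)C(C)(C)C
F6 | step 3 | 2-[5-(3-{[tert-butyl(dimethyl)silyl]oxy}propyl)-2,4-bis(methoxymethoxy)phenyl]-2-methylpropanal | COCOc1cc(OCOC)c(C(C)(C)C=O)cc1CCCO[Si](C)(C)C(C)(C)C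
F7 | step 3 | tert-butyl{3-[2,4-bis(methoxymethoxy)-5-(2-methylbut-3-en-2-yl)phenyl]propoxy}dimethylsilane | COCOc1cc(OCOC)c(C(C)(C)C=C)cc1CCCO[Si](C)(C)C(C)(C)C
F8 | step 8 | aryllithium from 13 | COCOc1cc(OCOC)c(C(C)(C)C=C)cc1CCCc1cc(OCOC)c(OCOC)c(CC=C(C)C)c1[Li]
F9 | step 8 | arylcopper from F8 | COCOc1cc(OCOC)c(C(C)(C)C=C)cc1CCCc1cc(OCOC)c(OCOC)c(CC=C(C)C)c1[Cu]
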